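**Retrosynthetic overview**
- Feature: ring A carries three different oxygens (O1 on C8a, OH on C7, OMe on C5) around the alkylated C8. C8a and C7 lie ortho and para to C4a, which bears the C4 carbonyl, so these two oxygens can be held as C–F bonds until that carbonyl is in place. Only O5 is an ether from the start.
- C7–OH ⇒ C7–F (SNAr with a hydroxide surrogate on the finished flavone). Ring C ⇒ cut at O1–C8a to a 1-(2,4-difluoroaryl)-3-aryl-1,3-diketone (intramolecular SNAr).
- Diketone ⇒ crossed Claisen condensation of the difluoroacetophenone with bis-MOM methyl resorcylate. Acetyl group ⇒ lithiation of the ring C–H between F and OMe.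
- Side chain ⇒ aldol condensation of 2,6-difluoro-4-methoxybenzaldehyde with 6,6-dimethyl-δ-valerolactone, then asymmetric hydrogenation (sets the only stereocentre), then lactone C=O → Weinreb amide → methyl ketone → isopropenyl.
- Ring order: rings A and B are bought, the lactone is a temporary ring that is opened again, and ring C is the only ring of the target that is built.

Key step: step 11

Assumption: the stereocentre is read from the SMILES as R (isopropenyl > CH2-aryl > CH2CH2 > H), a descriptor that holds for every intermediate from 8 on, and the ligand enantiomer for step 3 is the one that a trial run shows to give (R)-8.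

**Step 1**
Reactants: 1 ethyl 5-oxohexanoate
Product: 3 6,6-dimethyloxan-2-one (6,6-dimethyl-δ-valerolactone), via bromomagnesium alkoxide 2 (not isolated)
Conditions: MeMgBr (1.05 equiv), THF, −78 °C → rt; aq NH4Cl; cat. TsOH, CH2Cl2, rt
Reagents that add atoms: methylmagnesium bromide, C[Mg]Br
Why: Chemoselective Grignard addition, in which the ketone reacts much faster than the ester at −78 °C and the tertiary alkoxide closes onto the ester on warming (lactonisation helped by the gem-dimethyl effect) only after the Grignard reagent has been used up.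

**Step 2**
Reactants: 3 6,6-dimethyloxan-2-one; 4 2,6-difluoro-4-methoxybenzaldehyde
Product: 7 (3E)-3-[(2,6-difluoro-4-methoxyphenyl)methylidene]-6,6-dimethyloxan-2-one, via lithium aldolate 5 (not isolated), via aldol acetate 6 (not isolated)
Conditions: LDA (1.05 equiv), THF, −78 °C; 4; Ac2O (1.5 equiv), −78 °C → rt; DBU (2.5 equiv), rt → 50 °C
Reagents that add atoms: none
Why: Aldol condensation run in one flask, in which the lactone lithium enolate adds to the non-enolisable aldehyde, the aldolate is trapped as its acetate, and DBU-induced E1cB elimination gives the thermodynamically preferred E-alkene (aryl trans to the lactone carbonyl), the single geometry that step 3 needs.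

**Step 3**
Reactants: 7 (3E)-3-[(2,6-difluoro-4-methoxyphenyl)methylidene]-6,6-dimethyloxan-2-one
Product: 8 (3R)-3-[(2,6-difluoro-4-methoxyphenyl)methyl]-6,6-dimethyloxan-2-one
Conditions: [Ir(cod)(L*)]BArF (1 mol %, L* = spiro phosphine–oxazoline of SpinPHOX type), H2 (50 bar), CH2Cl2, rt
Reagents that add atoms: none
Why: Iridium–phosphine-oxazoline-catalysed asymmetric hydrogenation of an exocyclic α-arylidene lactone, a known substrate class, in which the E-configured trisubstituted alkene binds to the chiral iridium hydride by one face and takes up both hydrogens there, so that C3 of the lactone (the later side-chain stereocentre) is set as R under catalyst control, the aryl fluorides stay untouched, and recrystallisation of 8 remains available to raise the enantiomeric purity.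

**Step 4**
Reactants: 8 (3R)-3-[(2,6-difluoro-4-methoxyphenyl)methyl]-6,6-dimethyloxan-2-one
Product: 9 (2R)-2-[(2,6-difluoro-4-methoxyphenyl)methyl]-5-hydroxy-N-methoxy-N,5-dimethylhexanamide
Conditions: MeNH(OMe)·HCl (3 equiv), AlMe3 (3 equiv), CH2Cl2, 0 °C → rt; aq Rochelle salt
Reagents that add atoms: N,O-dimethylhydroxylamine hydrochloride, CNOC.Cl
Why: Weinreb aminolysis of a lactone, in which the weakly basic and strongly Lewis-acidic aluminium amide opens the ring irreversibly as the aluminium alkoxide and does not enolise the α-stereocentre.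

**Step 5**
Reactants: 9 (2R)-2-[(2,6-difluoro-4-methoxyphenyl)methyl]-5-hydroxy-N-methoxy-N,5-dimethylhexanamide
Product: 10 (2R)-2-[(2,6-difluoro-4-methoxyphenyl)methyl]-N-methoxy-N,5-dimethyl-5-(triethylsilyloxy)hexanamide
Conditions: TESOTf (1.3 equiv), 2,6-lutidine (2 equiv), CH2Cl2, −40 → 0 °C
Reagents that add atoms: triethylsilyl trifluoromethanesulfonate, CC[Si](CC)(CC)OS(=O)(=O)C(F)(F)F
Why: Silyl triflate silylation, needed for a hindered tertiary alcohol, gives a TES ether that blocks relactonisation and later hemiketal formation and masks the acidic OH for the organometallic steps that follow.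

**Step 6**
Reactants: 10 (2R)-2-[(2,6-difluoro-4-methoxyphenyl)methyl]-N-methoxy-N,5-dimethyl-5-(triethylsilyloxy)hexanamide
Product: 11 (3R)-3-[(2,6-difluoro-4-methoxyphenyl)methyl]-6-methyl-6-(triethylsilyloxy)heptan-2-one
Conditions: MeMgBr (2 equiv), THF, 0 °C; cold aq NH4Cl
Reagents that add atoms: methylmagnesium bromide, C[Mg]Br
Why: Weinreb ketone synthesis, in which the chelated tetrahedral adduct lasts until the cold quench, so that no second addition occurs and the free ketone never meets base.

**Step 7**
Reactants: 11 (3R)-3-[(2,6-difluoro-4-methoxyphenyl)methyl]-6-methyl-6-(triethylsilyloxy)heptan-2-one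
Product: 12 1,3-difluoro-5-methoxy-2-[(2R)-5-methyl-2-(prop-1-en-2-yl)-5-(triethylsilyloxy)hexyl]benzene
Conditions: Ph3PCH3Br (1.6 equiv), KHMDS (1.5 equiv), THF, 0 °C; 11, −20 °C → rt
Reagents that add atoms: methyltriphenylphosphonium bromide, C[P+](c1ccccc1)(c1ccccc1)c1ccccc1.[Br-]
Why: Wittig methylenation with the ylide made from less base than phosphonium salt, so that the only competing enolisation is the kinetically preferred one at the methyl group, which leaves the stereocentre alone, and after this step that carbon can no longer epimerise.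

**Step 8**
Reactants: 12 1,3-difluoro-5-methoxy-2-[(2R)-5-methyl-2-(prop-1-en-2-yl)-5-(triethylsilyloxy)hexyl]benzene
Product: 14 1-{2,4-difluoro-6-methoxy-3-[(2R)-5-methyl-2-(prop-1-en-2-yl)-5-(triethylsilyloxy)hexyl]phenyl}ethan-1-one, via aryllithium 13 (not isolated)
Conditions: s-BuLi (1.15 equiv), THF, −78 °C, 1 h; MeC(O)N(OMe)Me (1.5 equiv), −78 → 0 °C; aq NH4Cl
Reagents that add atoms: N-methoxy-N-methylacetamide, CON(C)C(C)=O
Why: Directed ortho-metalation followed by Weinreb acylation, in which the ring hydrogen flanked by F and OMe is by far the most acidic C–H (the two such positions are equivalent by rotation about the CH2–aryl bond), the ortho-fluoroaryllithium does not collapse to a benzyne at −78 °C, and the acylation stops at the ketone.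

**Step 9**
Reactants: 15 methyl 2,4-dihydroxybenzoate
Product: 16 methyl 2,4-bis(methoxymethoxy)benzoate
Conditions: NaH (2.5 equiv), MOMCl (2.5 equiv), DMF, 0 °C → rt
Reagents that add atoms: chloromethyl methyl ether, COCCl
Why: Williamson-type O-alkylation of both phenoxides, with NaH chosen because the 2-OH is hydrogen-bonded to the ester and resists amine bases.

**Step 10**
Reactants: 14 1-{2,4-difluoro-6-methoxy-3-[(2R)-5-methyl-2-(prop-1-en-2-yl)-5-(triethylsilyloxy)hexyl]phenyl}ethan-1-one; 16 methyl 2,4-bis(methoxymethoxy)benzoate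
Product: 17 1-{2,4-difluoro-6-methoxy-3-[(2R)-5-methyl-2-(prop-1-en-2-yl)-5-(triethylsilyloxy)hexyl]phenyl}-3-[2,4-bis(methoxymethoxy)phenyl]propane-1,3-dione
Conditions: 14, LiHMDS (2.5 equiv), THF, −78 °C; 16 (1.2 equiv), −78 °C → rt; pH 6 buffer
Reagents that add atoms: none
Why: Crossed Claisen condensation in which only the ketone can enolise, excess base pulls the equilibrium by deprotonating the 1,3-diketone, the fluorinated ring is present only as electron-rich enolates that lithium methoxide does not attack, and lithium chelation holds the diketonate in a U shape that delays ring closure until step 11.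

**Step 11**
Reactants: 17 1-{2,4-difluoro-6-methoxy-3-[(2R)-5-methyl-2-(prop-1-en-2-yl)-5-(triethylsilyloxy)hexyl]phenyl}-3-[2,4-bis(methoxymethoxy)phenyl]propane-1,3-dione
Product: 18 7-fluoro-5-methoxy-2-[2,4-bis(methoxymethoxy)phenyl]-8-[(2R)-5-methyl-2-(prop-1-en-2-yl)-5-(triethylsilyloxy)hexyl]-4H-chromen-4-one
Conditions: K2CO3 (2 equiv), DMSO (0.05 M), 80 °C
Reagents that add atoms: none
Why: Carbonate deprotonates the 1,3-diketone, and after rotation about the C3–C4 bond the enolate oxygen on the B-ring side adds to the fluorine-bearing carbon ortho to the aroyl group (the future C8a); the Meisenheimer adduct, whose charge is taken up by the C4 carbonyl, then loses fluoride and forms the O1–C8a bond. The closest known reaction type is the base-mediated intramolecular SNAr (O-arylation) of 1-(2-haloaryl)-1,3-diketones to flavones, which runs best with fluoride as leaving group. Ring C closes as a six-membered ring by ipso addition–elimination, and the planar conjugated γ-pyranone that results makes the step irreversible. No stereocentre is formed, and the side-chain stereocentre is neither acidic nor close to the reacting atoms. The step must pick one of three possible leaving groups: the para fluoride cannot be reached by the tethered oxygen, and the ortho methoxy group, which can be reached, sits on a far less electrophilic carbon and is a much poorer nucleofuge, so that only the ortho C–F bond should break. Dilution disfavours intermolecular attack of the diketonate on the para C–F bond, DMSO in place of DMF keeps dimethylamine away from that bond, and partial loss of the TES group to the released fluoride would do no harm because the free tertiary alcohol is tolerated in steps 12 and 13.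

**Step 12**
Reactants: 18 7-fluoro-5-methoxy-2-[2,4-bis(methoxymethoxy)phenyl]-8-[(2R)-5-methyl-2-(prop-1-en-2-yl)-5-(triethylsilyloxy)hexyl]-4H-chromen-4-one
Product: 20 7-hydroxy-5-methoxy-2-[2,4-bis(methoxymethoxy)phenyl]-8-[(2R)-5-methyl-2-(prop-1-en-2-yl)-5-(triethylsilyloxy)hexyl]-4H-chromen-4-one, via sulfonylethyl ether 19 (not isolated)
Conditions: MeSO2CH2CH2OH (1.5 equiv), NaH (3.5 equiv), DMF, 0 °C → rt; aq NH4Cl
Reagents that add atoms: 2-(methylsulfonyl)ethanol, CS(=O)(=O)CCO
Why: SNAr with a hydroxide surrogate followed by E1cB elimination, in which the alkoxide attacks C7 (the only C–F bond left, para to C4a and thus activated by the C4 carbonyl) and excess base then expels methyl vinyl sulfone from the ether, which leaves the 7-phenoxide, whose charge shields the flavone from further nucleophilic attack.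

**Step 13**
Reactants: 20 7-hydroxy-5-methoxy-2-[2,4-bis(methoxymethoxy)phenyl]-8-[(2R)-5-methyl-2-(prop-1-en-2-yl)-5-(triethylsilyloxy)hexyl]-4H-chromen-4-one
Product: 21 2-(2,4-dihydroxyphenyl)-7-hydroxy-8-[(2R)-5-hydroxy-5-methyl-2-(prop-1-en-2-yl)hexyl]-5-methoxy-4H-chromen-4-one (CNP0256984.1)
Conditions: HCl (ca. 1 M) in MeOH–H2O 9:1, 40 °C, stopped as soon as the 2'-MOM ether has gone
Reagents that add atoms: none
Why: Acid-catalysed solvolysis of the two aryl MOM acetals and of the TES ether in one operation, at an acidity and temperature below what is needed to ionise the tertiary alcohol or to protonate the 1,1-disubstituted alkene, and with the aryl methyl ether and the non-acidic stereocentre unaffected.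

**Compound list**
1 | ethyl 5-oxohexanoate | CCOC(=O)CCCC(C)=O | starting material
2 | bromomagnesium alkoxide of ethyl 5-hydroxy-5-methylhexanoate | CCOC(=O)CCCC(C)(C)O[Mg]Br | intermediate
3 | 6,6-dimethyloxan-2-one | CC1(C)CCCC(=O)O1 | intermediate
4 | 2,6-difluoro-4-methoxybenzaldehyde | COc1cc(F)c(C=O)c(F)c1 | starting material
5 | lithium aldolate of 3-[(2,6-difluoro-4-methoxyphenyl)(hydroxy)methyl]-6,6-dimethyloxan-2-one (diastereomer mixture) | [Li]OC(c1c(F)cc(OC)cc1F)C1CCC(C)(C)OC1=O | intermediate
6 | (2,6-difluoro-4-methoxyphenyl)(6,6-dimethyl-2-oxooxan-3-yl)methyl acetate (diastereomer mixture) | CC(=O)OC(c1c(F)cc(OC)cc1F)C1CCC(C)(C)OC1=O | intermediate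
7 | (3E)-3-[(2,6-difluoro-4-methoxyphenyl)methylidene]-6,6-dimethyloxan-2-one | O=C1OC(C)(C)CC/C1=C\c1c(F)cc(OC)cc1F | intermediate
8 | (3R)-3-[(2,6-difluoro-4-methoxyphenyl)methyl]-6,6-dimethyloxan-2-one | O=C1OC(C)(C)CC[C@@H]1Cc1c(F)cc(OC)cc1F | intermediate
9 | (2R)-2-[(2,6-difluoro-4-methoxyphenyl)methyl]-5-hydroxy-N-methoxy-N,5-dimethylhexanamide | CON(C)C(=O)[C@H](CCC(C)(C)O)Cc1c(F)cc(OC)cc1F | intermediate
10 | (2R)-2-[(2,6-difluoro-4-methoxyphenyl)methyl]-N-methoxy-N,5-dimethyl-5-(triethylsilyloxy)hexanamide | CON(C)C(=O)[C@H](CCC(C)(C)O[Si](CC)(CC)CC)Cc1c(F)cc(OC)cc1F | intermediate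
11 | (3R)-3-[(2,6-difluoro-4-methoxyphenyl)methyl]-6-methyl-6-(triethylsilyloxy)heptan-2-one | CC(=O)[C@H](CCC(C)(C)O[Si](CC)(CC)CC)Cc1c(F)cc(OC)cc1F | intermediate
12 | 1,3-difluoro-5-methoxy-2-[(2R)-5-methyl-2-(prop-1-en-2-yl)-5-(triethylsilyloxy)hexyl]benzene | C=C(C)[C@H](CCC(C)(C)O[Si](CC)(CC)CC)Cc1c(F)cc(OC)cc1F | intermediate
13 | aryllithium of 12, lithium on the ring carbon between F and OMe | C=C(C)[C@H](CCC(C)(C)O[Si](CC)(CC)CC)Cc1c(F)cc(OC)c([Li])c1F | intermediate
14 | 1-{2,4-difluoro-6-methoxy-3-[(2R)-5-methyl-2-(prop-1-en-2-yl)-5-(triethylsilyloxy)hexyl]phenyl}ethan-1-one | C=C(C)[C@H](CCC(C)(C)O[Si](CC)(CC)CC)Cc1c(F)cc(OC)c(C(C)=O)c1F | intermediate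
15 | methyl 2,4-dihydroxybenzoate | COC(=O)c1ccc(O)cc1O | starting material
16 | methyl 2,4-bis(methoxymethoxy)benzoate | COCOc1ccc(C(=O)OC)c(OCOC)c1 | intermediate
17 | 1-{2,4-difluoro-6-methoxy-3-[(2R)-5-methyl-2-(prop-1-en-2-yl)-5-(triethylsilyloxy)hexyl]phenyl}-3-[2,4-bis(methoxymethoxy)phenyl]propane-1,3-dione | C=C(C)[C@H](CCC(C)(C)O[Si](CC)(CC)CC)Cc1c(F)cc(OC)c(C(=O)CC(=O)c2ccc(OCOC)cc2OCOC)c1F | intermediate
18 | 7-fluoro-5-methoxy-2-[2,4-bis(methoxymethoxy)phenyl]-8-[(2R)-5-methyl-2-(prop-1-en-2-yl)-5-(triethylsilyloxy)hexyl]-4H-chromen-4-one | C=C(C)[C@H](CCC(C)(C)O[Si](CC)(CC)CC)Cc1c(F)cc(OC)c2c(=O)cc(-c3ccc(OCOC)cc3OCOC)oc12 | intermediate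
19 | 7-[2-(methylsulfonyl)ethoxy] analogue of 18 | C=C(C)[C@H](CCC(C)(C)O[Si](CC)(CC)CC)Cc1c(OCCS(C)(=O)=O)cc(OC)c2c(=O)cc(-c3ccc(OCOC)cc3OCOC)oc12 | intermediate
20 | 7-hydroxy-5-methoxy-2-[2,4-bis(methoxymethoxy)phenyl]-8-[(2R)-5-methyl-2-(prop-1-en-2-yl)-5-(triethylsilyloxy)hexyl]-4H-chromen-4-one | C=C(C)[C@H](CCC(C)(C)O[Si](CC)(CC)CC)Cc1c(O)cc(OC)c2c(=O)cc(-c3ccc(OCOC)cc3OCOC)oc12 | intermediate
21 | 2-(2,4-dihydroxyphenyl)-7-hydroxy-8-[(2R)-5-hydroxy-5-methyl-2-(prop-1-en-2-yl)hexyl]-5-methoxy-4H-chromen-4-one | C=C(C)[C@H](CCC(C)(C)O)Cc1c(O)cc(OC)c2c(=O)cc(-c3ccc(O)cc3O)oc12 | target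

**Step count**
Total step count: 13.
Longest linear sequence: 12 (steps 1–8 and 10–13); step 9 is the one-step side branch.

**Steps most likely to fail**

**Step 12 (hydroxylation at C7).**
- What may go wrong: the alkoxide may add reversibly to C2 and open the pyranone faster than it attacks C7. C7 is flanked by the branched alkyl group and is activated only by a vinylogous ester carbonyl.
- Fallback: it sets out from 14 and returns at 20, and places the oxygen before the pyranone exists.
  - 14 is heated with sodium allyloxide in allyl alcohol at 60 °C. The protic medium keeps the ketone largely un-enolised. The fluoride para to the acetyl group has only one large neighbour, so it should react ahead of the ortho fluoride wedged between acetyl and alkyl groups. This gives 1-{4-(allyloxy)-2-fluoro-6-methoxy-3-alkylphenyl}ethan-1-one F1.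
  - Claisen condensation with 16 under the conditions of step 10 gives the allyloxy diketone F2.
  - The same O1–C8a ring closure as in step 11 gives the 7-allyloxyflavone F3.
  - Pd(PPh3)4 (cat.) with morpholine in THF at rt removes the allyl group without touching the isopropenyl group and delivers 20.

**Step 3 (asymmetric hydrogenation).**
- What may go wrong: facial discrimination may be poor, because the di-ortho-fluorinated aryl group is twisted out of the alkene plane, or turnover may be slow.
- Fallback: it sets out from 4 and returns at 9, and sets the stereocentre by an auxiliary-controlled Evans alkylation of predictable sense.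
  - NaBH4 in MeOH reduces 4 to (2,6-difluoro-4-methoxyphenyl)methanol F4.
  - PBr3 in CH2Cl2 at 0 °C gives 2-(bromomethyl)-1,3-difluoro-5-methoxybenzene F5.
  - Purchased 5-methylhex-4-enoic acid is coupled with purchased (S)-4-benzyloxazolidin-2-one (PivCl, Et3N, LiCl, THF) to give (4S)-4-benzyl-3-(5-methylhex-4-enoyl)oxazolidin-2-one F6.
  - The chelated Z-sodium enolate of F6 (NaHMDS, THF, −78 °C) is alkylated by F5 on the face opposite the benzyl group, which gives the (2R)-alkylated imide F7. Its minor diastereomer can be removed by chromatography.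
  - MeNH(OMe)·HCl/AlMe3 converts F7 into the unsaturated Weinreb amide F8.
  - Mukaiyama hydration of its only alkene (cat. Mn(dpm)3, PhSiH3, O2, i-PrOH) places the tertiary hydroxyl group and gives 9.
  - This material also serves to confirm the configuration of 8.

**Step 13 (global deprotection).**
- What may go wrong: the tertiary alcohol may ionise, or the isopropenyl group may be protonated and then captured by the neighbouring 7-OH (chroman formation), before the slower 2'-MOM ether has been cleaved.
- Fallback: it sets out from 20 and returns at 21, and takes the two kinds of protecting group off separately without Brønsted acid.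
  - TMSOTf with 2,2'-bipyridyl in MeCN at 0 °C → rt exchanges the aryl MOM ethers (and the free 7-OH) for silyl ethers to give the tris(trimethylsilyl) ether F9.
  - F9 is hydrolysed by added water in the same flask to the 7,2',4'-trihydroxyflavone TES ether F10.
  - HF·pyridine in THF–pyridine at 0 °C → rt then removes the tertiary TES ether and gives 21.

**Further compounds**
F1 | step 12 | 1-{4-(allyloxy)-2-fluoro-6-methoxy-3-[(2R)-5-methyl-2-(prop-1-en-2-yl)-5-(triethylsilyloxy)hexyl]phenyl}ethan-1-one | C=C(C)[C@H](CCC(C)(C)O[Si](CC)(CC)CC)Cc1c(OCC=C)cc(OC)c(C(C)=O)c1F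
F2 | step 12 | 1-{4-(allyloxy)-2-fluoro-6-methoxy-3-[(2R)-5-methyl-2-(prop-1-en-2-yl)-5-(triethylsilyloxy)hexyl]phenyl}-3-[2,4-bis(methoxymethoxy)phenyl]propane-1,3-dione | C=C(C)[C@H](CCC(C)(C)O[Si](CC)(CC)CC)Cc1c(OCC=C)cc(OC)c(C(=O)CC(=O)c2ccc(OCOC)cc2OCOC)c1F
F3 | step 12 | 7-(allyloxy)-5-methoxy-2-[2,4-bis(methoxymethoxy)phenyl]-8-[(2R)-5-methyl-2-(prop-1-en-2-yl)-5-(triethylsilyloxy)hexyl]-4H-chromen-4-one | C=C(C)[C@H](CCC(C)(C)O[Si](CC)(CC)CC)Cc1c(OCC=C)cc(OC)c2c(=O)cc(-c3ccc(OCOC)cc3OCOC)oc12
F4 | step 3 | (2,6-difluoro-4-methoxyphenyl)methanol | COc1cc(F)c(CO)c(F)c1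
F5 | step 3 | 2-(bromomethyl)-1,3-difluoro-5-methoxybenzene | COc1cc(F)c(CBr)c(F)c1
F6 | step 3 | (4S)-4-benzyl-3-(5-methylhex-4-enoyl)oxazolidin-2-one | O=C1OC[C@H](Cc2ccccc2)N1C(=O)CCC=C(C)C
F7 | step 3 | (4S)-4-benzyl-3-{(2R)-2-[(2,6-difluoro-4-methoxyphenyl)methyl]-5-methylhex-4-enoyl}oxazolidin-2-one | O=C1OC[C@H](Cc2ccccc2)N1C(=O)[C@H](CC=C(C)C)Cc1c(F)cc(OC)cc1F
F8 | step 3 | (2R)-2-[(2,6-difluoro-4-methoxyphenyl)methyl]-N-methoxy-N,5-dimethylhex-4-enamide | CON(C)C(=O)[C@H](CC=C(C)C)Cc1c(F)cc(OC)cc1F
F9 | step 13 | 5-methoxy-7-(trimethylsilyloxy)-2-[2,4-bis(trimethylsilyloxy)phenyl]-8-[(2R)-5-methyl-2-(prop-1-en-2-yl)-5-(triethylsilyloxy)hexyl]-4H-chromen-4-one | C=C(C)[C@H](CCC(C)(C)O[Si](CC)(CC)CC)Cc1c(O[Si](C)(C)C)cc(OC)c2c(=O)cc(-c3ccc(O[Si](C)(C)C)cc3O[Si](C)(C)C)oc12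
F10 | step 13 | 2-(2,4-dihydroxyphenyl)-7-hydroxy-5-methoxy-8-[(2R)-5-methyl-2-(prop-1-en-2-yl)-5-(triethylsilyloxy)hexyl]-4H-chromen-4-one | C=C(C)[C@H](CCC(C)(C)O[Si](CC)(CC)CC)Cc1c(O)cc(OC)c2c(=O)cc(-c3ccc(O)cc3O)oc12
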